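**Plan**
- Retrosynthetic cuts, in order: the O7–CH2 bond of the prenyl ether; the two ring A bonds C7–C8 and C4a–C5; the C2–C1' bond to the dimethoxyphenyl ring; the C–Br bond of a brominated allomaltol.
- Enabling feature: ring C is a 2-aryl-3-oxy-4-pyranone in which the C8 methyl carbon (γ-position of the vinylogous ester) and ring carbon C4a are both nucleophilic. The C7–C6–C5 part of ring A is at the oxidation level of a β-keto aldehyde, so a three-carbon ester–acetal completes the ring.
- Forward: ring C is bought as allomaltol, ring B is attached by Suzuki coupling, ring A is annulated onto ring C by Claisen acylation and acid-driven cyclodehydrative aromatisation, and the prenyl ether is made last.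
- Stereochemistry: the target has no stereocentre and no stereogenic double bond, so nothing has to be set.

Key step: step 4

Assumption: allomaltol is treated as a purchasable pyranone; positions in the pyranone intermediates are named by the flavone numbering they acquire (O1, C2, C3, C4, C4a, C5 to C8, C8a).

**Step 1**
Reactants: 1 allomaltol (5-hydroxy-2-methyl-4H-pyran-4-one)
Product: 2 2-bromo-3-hydroxy-6-methyl-4H-pyran-4-one
Conditions: NBS (1.05 equiv), MeCN, 0 °C to rt, dark
Reagents that add atoms: N-bromosuccinimide, O=C1CCC(=O)N1Br
Why: Electrophilic bromination of the enolic hydroxypyranone should occur at the ring carbon next to the hydroxyl (the enol β-carbon), the site at which this ring system also takes aldol and Mannich electrophiles, and the methyl group is untouched under non-radical conditions.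

**Step 2**
Reactants: 2 2-bromo-3-hydroxy-6-methyl-4H-pyran-4-one
Product: 3 2-bromo-3-(methoxymethoxy)-6-methyl-4H-pyran-4-one
Conditions: MOMCl (1.2 equiv), K2CO3, acetone, 0 °C to rt
Reagents that add atoms: chloromethyl methyl ether, COCCl
Why: Williamson-type O-alkylation of the acidic enolic hydroxyl with the reactive α-chloro ether should give the methoxymethyl acetal, which masks the only acidic proton before the strong-base step and is removed by acid later.

**Step 3**
Reactants: 3 2-bromo-3-(methoxymethoxy)-6-methyl-4H-pyran-4-one; 4 3,4-dimethoxyphenylboronic acid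
Product: 5 2-(3,4-dimethoxyphenyl)-3-(methoxymethoxy)-6-methyl-4H-pyran-4-one
Conditions: Pd(PPh3)4 (5 mol %), K2CO3, DME–H2O, 80 °C
Reagents that add atoms: none
Why: Suzuki–Miyaura coupling; the C–Br bond is that of a vinylogous acyl bromide and should add oxidatively to zerovalent palladium with ease, while the acetal, the methyl group and the pyranone tolerate mild aqueous carbonate.

**Step 4**
Reactants: 5 2-(3,4-dimethoxyphenyl)-3-(methoxymethoxy)-6-methyl-4H-pyran-4-one; 6 methyl 3,3-dimethoxypropanoate
Product: 9 3,7-dihydroxy-3',4'-dimethoxyflavone, via lithium dienolate 7 (not isolated), via β-keto acetal 8 (not isolated)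
Conditions: LiN(SiMe3)2 (2.3 equiv), THF, −78 °C; 6 (1.3 equiv) added last, −78 to −30 °C; then HCl in MeOH (excess), −30 to 60 °C
Reagents that add atoms: none
Why: Proposed new method: deprotonation of 5 at its C6 methyl group, the γ-position of the vinylogous ester, should give cross-conjugated dienolate 7, whose exocyclic carbon adds to the ester carbonyl of 6 in a Claisen acylation (C8–C7), the second equivalent of base holding the more acidic product as its enolate until the acid quench releases β-keto acetal 8. In methanolic HCl the acetal of 8 should ionise to an oxocarbenium ion (or its β-methoxyenone equivalent) at the future C5, which is captured by the future C4a, the α-carbon of the vinylogous ester O1–C8a=C4a–C4=O and the enol carbon of the dienol tautomer, so that ring A closes in a Baldwin-favoured 6-exo-trig mode with respect to the cation (C4a–C5); the same event can be read as a 6π-electrocyclisation of the trienol. Elimination of the second methanol and tautomerisation of the C7 ketone to the phenol then aromatise ring A irreversibly, and the acid also cleaves the methoxymethyl ether, whose fragment methanol traps as dimethoxymethane so that no formaldehyde equivalent remains to attack the new phenol. The closest known reaction types are Claisen acylations of laterally lithiated 2-methyl-4-pyranones, aldol-type closures of pyranone-bearing polyketone chains onto the pyranone ring carbon, and Bradsher-type acid-mediated cyclodehydrative benzannulations of β-keto acetals. No stereocentre is formed; the selectivity needed is the placing of the ring A oxygen, and the polarity of 6 secures it, because its acyl carbon can only be reached by the methyl-derived carbanion and so ends as the phenolic C7, while its acetal carbon can only be reached by C4a and so ends as the unsubstituted C5. Chemoselectivity in the closure is helped by the substitution of 5: C2 and C3 are blocked, the dimethoxyphenyl ring cannot reach the cation, and C4a is the only carbon nucleophile placed for a six-membered ring.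

**Step 5**
Reactants: 9 3,7-dihydroxy-3',4'-dimethoxyflavone; 10 prenyl bromide (1-bromo-3-methylbut-2-ene)
Product: 11 3-hydroxy-3',4'-dimethoxy-7-(3-methylbut-2-enyloxy)flavone (the target)
Conditions: 10 (1.05 equiv), K2CO3 (1.1 equiv), DMF, N2, 0 °C to rt
Reagents that add atoms: none
Why: Williamson etherification (SN2) with a single equivalent of weak base should occur at O7, because the 7-hydroxyl is a vinylogous carboxylic acid para to C4=O and is deprotonated first, whereas the 3-hydroxyl is less acidic and held in a hydrogen bond to C4=O.

**Compound list**
1 | allomaltol (5-hydroxy-2-methyl-4H-pyran-4-one) | Cc1cc(=O)c(O)co1 | starting material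
2 | 2-bromo-3-hydroxy-6-methyl-4H-pyran-4-one | Cc1cc(=O)c(O)c(Br)o1 | intermediate
3 | 2-bromo-3-(methoxymethoxy)-6-methyl-4H-pyran-4-one | COCOc1c(Br)oc(C)cc1=O | intermediate
4 | 3,4-dimethoxyphenylboronic acid | COc1ccc(B(O)O)cc1OC | starting material
5 | 2-(3,4-dimethoxyphenyl)-3-(methoxymethoxy)-6-methyl-4H-pyran-4-one | COCOc1c(-c2ccc(OC)c(OC)c2)oc(C)cc1=O | intermediate
6 | methyl 3,3-dimethoxypropanoate | COC(=O)CC(OC)OC | starting material
7 | lithium 2-(3,4-dimethoxyphenyl)-3-(methoxymethoxy)-6-methylidene-6H-pyran-4-olate (dienolate of 5, formed in the flask) | [Li+].[O-]C1=CC(=C)OC(c2ccc(OC)c(OC)c2)=C1OCOC | intermediate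
8 | 6-(4,4-dimethoxy-2-oxobutyl)-2-(3,4-dimethoxyphenyl)-3-(methoxymethoxy)-4H-pyran-4-one (β-keto acetal, formed in the flask) | COCOc1c(-c2ccc(OC)c(OC)c2)oc(CC(=O)CC(OC)OC)cc1=O | intermediate
9 | 3,7-dihydroxy-3',4'-dimethoxyflavone [2-(3,4-dimethoxyphenyl)-3,7-dihydroxy-4H-chromen-4-one] | COc1ccc(-c2oc3cc(O)ccc3c(=O)c2O)cc1OC | intermediate
10 | prenyl bromide (1-bromo-3-methylbut-2-ene) | CC(C)=CCBr | starting material
11 | 2-(3,4-dimethoxyphenyl)-3-hydroxy-7-(3-methylbut-2-enyloxy)-4H-chromen-4-one | COc1ccc(-c2oc3cc(OCC=C(C)C)ccc3c(=O)c2O)cc1OC | target

**Step count**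
Total steps: 5. Longest linear sequence: 5 steps (1 → 2 → 3 → 5 → 9 → 11).

**Steps most likely to fail**

Step 4 (proposed new method). Two processes threaten it. In the base stage, proton transfer from the α-CH2 of ester 6 to the amide base or the dienolate, followed by β-elimination of methoxide, would use up the acyl donor before C8–C7 forms. In the acid stage, if attack by C4a of the partly protonated pyranone is too slow, the acetal would be hydrolysed and the formyl carbon lost by retro-Claisen cleavage, or the chain would condense intermolecularly. The fallback is the Algar–Flynn–Oyamada sequence, all of it known chemistry, which sets out from prenyl bromide 10 and comes back to the route at target 11. 2',4'-Dihydroxyacetophenone would be alkylated with 10 (K2CO3, acetone, reflux) at the unchelated 4'-hydroxyl to give 1-[2-hydroxy-4-(3-methylbut-2-enyloxy)phenyl]ethanone F1. Claisen–Schmidt condensation with 3,4-dimethoxybenzaldehyde (KOH, EtOH, rt) would give (E)-3-(3,4-dimethoxyphenyl)-1-[2-hydroxy-4-(3-methylbut-2-enyloxy)phenyl]prop-2-en-1-one F2. Alkaline H2O2 (NaOH, MeOH, 0 °C to rt) would then close and oxidise ring C to give 11, the prenyl ether being inert to these conditions.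

Step 5. Site selectivity may be lost, with alkylation at O3 in addition to or instead of O7 once more than one oxygen is deprotonated. The fallback sets out from 9 and comes back at 11 by differentiating the two hydroxyls through their esters. Acetylation (Ac2O, pyridine, rt) would give 3,7-diacetoxy-3',4'-dimethoxyflavone F3. Thiolysis of the more activated aryl ester (PhSH, imidazole, NMP, 0 °C) would give 3-acetoxy-7-hydroxy-3',4'-dimethoxyflavone F4. Mitsunobu etherification with 3-methylbut-2-en-1-ol (PPh3, DIAD, THF, 0 °C), neutral so that the enol acetate does not migrate, would give 3-acetoxy-3',4'-dimethoxy-7-(3-methylbut-2-enyloxy)flavone F5. Mild methanolysis (K2CO3, MeOH, rt) would then give 11.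

Step 3. Addition–elimination of hydroxide or carbonate at the bromine-bearing carbon of the vinylogous acyl bromide, and protodeboronation of the electron-rich boronic acid, may consume both partners before transmetalation. The fallback sets out from bromide 3 and comes back at 5 by a base-free, anhydrous Stille coupling. Its partner, tributyl(3,4-dimethoxyphenyl)stannane F6, would be made from 4-bromo-1,2-dimethoxybenzene by bromine–lithium exchange (n-BuLi, THF, −78 °C) and quenching with Bu3SnCl. F6 would then be coupled with 3 (Pd(PPh3)4, CuI, DMF, 80 °C) to give 5.

**Further compounds**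
F1 | step 4 | 1-[2-hydroxy-4-(3-methylbut-2-enyloxy)phenyl]ethanone | CC(=O)c1ccc(OCC=C(C)C)cc1O
F2 | step 4 | (E)-3-(3,4-dimethoxyphenyl)-1-[2-hydroxy-4-(3-methylbut-2-enyloxy)phenyl]prop-2-en-1-one | COc1ccc(/C=C/C(=O)c2ccc(OCC=C(C)C)cc2O)cc1OC
F3 | step 5 | 3,7-diacetoxy-3',4'-dimethoxyflavone | COc1ccc(-c2oc3cc(OC(C)=O)ccc3c(=O)c2OC(C)=O)cc1OC
F4 | step 5 | 3-acetoxy-7-hydroxy-3',4'-dimethoxyflavone | COc1ccc(-c2oc3cc(O)ccc3c(=O)c2OC(C)=O)cc1OC
F5 | step 5 | 3-acetoxy-3',4'-dimethoxy-7-(3-methylbut-2-enyloxy)flavone | COc1ccc(-c2oc3cc(OCC=C(C)C)ccc3c(=O)c2OC(C)=O)cc1OC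
F6 | step 3 | tributyl(3,4-dimethoxyphenyl)stannane | CCCC[Sn](CCCC)(CCCC)c1ccc(OC)c(OC)c1
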